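## Structural features

The target is a diarylheptanoid whose seven-carbon chain is closed through oxygen into an oxane ring. With the ring numbered O1 to C6, C2 carries a 2-(4-hydroxy-3-methoxyphenyl)ethyl chain (guaiacyl end), C4 a hydroxyl group and C6 a 4-hydroxy-3,5-dimethoxyphenyl ring (syringyl end) bonded directly to the ring. The three stereocentres C2, C4 and C6 are separated by CH2 groups, so none stands next to another; they are all cis, (2S,4R,6S) in the systematic name, and all equatorial on one chair. Both arenes are free phenols, the syringyl one the more electron-rich, and the C6–O1 bond is a benzylic ether para to that phenol, so it is open to acid ionisation, to hydrogenolysis and, through the phenol, to oxidation. The skeleton is plain; the real difficulty is to close the ring 2,6-cis from a single stereocentre on a flexible chain, to treat two similar electron-rich arenes differently, and to set C4 without opening the benzylic ether. The key step uses the fragile feature as the reactive one: the C6–H bond is benzylic, alpha to O1 and para to a phenol flanked by two methoxy groups, so two-electron oxidation of that phenol alone makes C6 an oxocarbenium carbon that a C5 nucleophile tethered through C4, C3 and C2 can attack.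

## Logic of the disconnections

**20 back to 18.** No skeletal bond is cut in the first two moves. The guaiacyl O–H bond of 20 is exchanged for an O–benzyl bond (19), and the C4–H bond of 19 is removed to leave the C4 ketone of 18. The benzyl group is there because the guaiacyl ring must be harder to oxidise than the syringyl phenol in the step that makes 18; an acyl group would widen that gap further but would not survive the alkoxide used earlier. The gain is the loss of the C4 stereocentre and of one of two competing phenols. The demands are axial hydride delivery to the 2,6-diequatorial chair and a hydrogenolysis that spares the benzylic C6–O1 bond.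

**18 back to 15.** The C5–C6 bond is cut, which opens the ring; C6 returns to a benzylic OCH2 group and C4/C5 to an enol acetate. C6 is the one position that oxidation of the free phenol alone can turn into a cation, and the enol acetate is a neutral nucleophile that leaves exactly the C4 ketone behind. The ring and the C6 stereocentre disappear, and an open chain with the single stereocentre C2 remains. The forward step must oxidise only the syringyl phenol and must close through a chair so that C2 dictates C6. The phenol is kept free in 15 on purpose: a silylated or alkylated syringyl ring would oxidise at about the same potential as the guaiacyl ring.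

**15 back to 13.** The phenol O–H bond of 15 is exchanged for an O–Si bond (14), and the vinylic C4–O bond of 14 is cut, which returns the enol acetate to the terminal alkyne of 13. A free para-hydroxybenzyl ether is the least stable function of the route, so it is revealed only after the alkyne has been converted at 80 °C in the presence of acetic acid, not before. The gain is a precursor with no labile group. The demands are Markovnikov addition of acetic acid to the alkyne and a desilylation that neither removes nor transfers the acetyl group.

**13 back to 8 and 12.** The benzylic O1–C6 bond is cut. This divides the molecule into two halves of similar size, each a few steps from a cheap arene, and leaves C2 in 8 as a plain secondary alcohol. The forward alkylation needs an alkoxide, so the phenol protection of 12 must withstand it; a triisopropylsilyl group is chosen over a smaller silyl group for that reason. 12 is an easily ionised bromide and must be made and used without delay.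

**8 back to 5 and 6.** The C2–C3 bond is cut. It is the only C–C bond formed at a stereocentre, and the cut gives an achiral aldehyde and a three-carbon reagent that brings C3, C4 and C5 with the alkyne in place. The demand is face selectivity from a catalyst, since 5 has no stereocentre to help.

**5 back to 1.** No C–C bond is cut, as 1 already holds the guaiacyl ring and all three side-chain carbons. The formyl group of 5 returns to the primary alcohol of 4, the C–O bond of 4 to the terminal alkene of 2, and the benzyl ether of 2 to the phenol of 1. The forward steps need anti-Markovnikov hydration and an oxidation that stops at the aldehyde.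

**12 back to 9.** Only functional groups change: the C–Br bond of 12 returns to the C–OH bond of 11, the carbinol of 11 to the formyl group of 10, and the O–Si bond of 10 to the phenol of 9. The one demand is that the hindered phenol accepts the bulky silyl group.

## Other disconnections considered

Alternative 1: The cut removes both bonds to C4 (C3–C4 and C4–C5). C4 becomes the carbanion carbon of 2-(tert-butyldimethylsilyl)-1,3-dithiane A1, C1 to C3 with the guaiacyl chain come from the alkyl epoxide A2, and C5–C6 with the syringyl ring from the aryl epoxide A3.
- Forward key step: lithiated A1 would open A2 at its CH2 end; a polar additive would trigger the 1,4-Brook shift of silicon to the new alkoxide and regenerate a dithiane anion; this would open A3 to give the open-chain adduct A4 in one flask.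
- In its favour: two C–C bonds and the whole C1–C7 chain in one operation, every step of an established type, and no oxidation-sensitive free phenol anywhere. On precedent and on convergence it is better than the chosen plan, whose key step has no direct precedent.
- Against it here: A4 has neither the ring nor a usable C4 carbonyl, and its C6 carbinol already has the configuration of the target, so closure by displacement at C6 would invert it. The ring must close through the benzylic cation or, after dithiane removal, through dehydration and oxa-Michael addition; both erase the C6 stereocentre that enantiopure A3 paid for. A3 is an electron-rich styrene oxide, prone to rearrangement and to attack at its benzylic carbon. The thioacetal must be removed beside two electron-rich arenes.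
- Comparison: both plans take C2 from a single-enantiomer building block and let ring closure set C6, so they are equal in stereocontrol. Mechanistically the alternative is a carbanion relay between two electrophiles, whereas the chosen plan makes C6 the electrophile by oxidation and forms ring and C5–C6 bond in one event. In step count the alternative is longer: its fragments need about as many steps as 8 and 12, and A4 then needs desilylation, ring closure, dithiane removal, reduction and debenzylation.

Alternative 2: The cut is the C2–C3 bond and, one stage further back, the two acetal C–O bonds at C2. This leads to the cis-disubstituted 4-methylidene-1,3-dioxane A6, assembled from the (S)-β-hydroxy acid A5 and 5 by acetalisation and carbonyl methylenation with Cp2TiMe2.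
- Forward key step: Me2AlCl would break the acetal C–O bond on the enol-ether side of A6, and the aluminium enolate and the C2 oxocarbenium ion would recombine through carbon in a chair to give the oxanone A7.
- In its favour: the reaction type is established for 2,6-cis-oxan-4-ones, and A7 has the same ring, ketone and relative configuration as 18. Both phenols travel as benzyl ethers, so no free phenol is handled and one hydrogenolysis frees both. On precedent it is better; on the stage reached it is the equal.
- Against it here: the only stereochemical information sits at C6, a benzylic carbon para to an alkoxy group. A strong Lewis acid may ionise the C6–O1 bond as well as the acetal bond, which would cost enantiomeric purity and not only diastereomeric purity. A5 must first be made as a single enantiomer, and pyrophoric titanium and aluminium alkyls are needed.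
- Comparison: the polarity pattern and the chair argument are the same; the bond formed differs (C2–C3 against C5–C6), as does the way to the cation (Lewis acid against anode). In the chosen plan the information is carried by C2, which is not benzylic and cannot ionise, a structural advantage. The step count is about equal: the route to A5, the acetalisation, the methylenation and the rearrangement roughly match steps 4 to 11.

Alternative 3: The cut passes through the syringyl ring itself. The two ring bonds between the methoxy-bearing carbons and the neighbouring CH carbons are broken, giving 1,3-dimethoxyacetone A8 and the aminoacrolein A9, in which the future ipso carbon is already bonded to C6 of a complete, silyl-protected oxane.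
- Forward key step: under base each α-carbon of A8 would condense with one of the two formyl-level carbons of A9, and loss of dimethylamine and water would aromatise the new ring to the phenol A10.
- In its favour: the phenol is born free and late, so nothing earlier must tolerate an oxidisable syringyl phenol, a labile para-hydroxybenzyl ether or a benzylic halide, and the task of telling two electron-rich arenes apart does not arise. On this point it is better than the chosen plan.
- Against it here: the key step forms no bond of the oxane and sets no stereocentre, so ring and stereotriad need a separate method first, and a two-carbon arm on C6 must then be raised to the aminoacrolein. In A9 the ring oxygen is beta to the carbon that becomes carbanionic when a nucleophile adds to the enaminal, so base can open the ring by β-elimination and put C6 at risk. The double condensation of an α,α'-dialkoxy ketone is less secure than that of simple ketones.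
- Comparison: structurally it spends the strategic step on an arene that 9 supplies ready-made. Mechanistically it is a carbonyl condensation sequence, against an oxidative C–H functionalisation. Both exploit the symmetry of the syringyl unit, where they are equal. In step count it is estimated to be clearly longer.

Key step: step 11

Remark: ring atoms keep the target numbering (O1, C2 with the arylethyl chain, C4 with OH, C6 with the syringyl ring) in all intermediates, whatever the locants of their systematic names.

Assumption: the (R)-configured phosphoric acid of step 4 is taken to send the propargyl group to the Re face of 5, as the accepted transition-state model predicts; if the sense proves opposite, the (S)-acid is used.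

## Route

Step 1
Reactants: 1 eugenol (4-allyl-2-methoxyphenol)
Product: 2 1-(benzyloxy)-2-methoxy-4-(prop-2-en-1-yl)benzene
Conditions: BnBr, K2CO3, acetone, reflux
Reagents that add atoms: benzyl bromide, BrCc1ccccc1
Why: Williamson ether synthesis: the phenoxide displaces bromide from the benzylic halide; the allyl group is inert to carbonate and no stereocentre is involved.

Step 2
Reactants: 2 1-(benzyloxy)-2-methoxy-4-(prop-2-en-1-yl)benzene
Product: 4 3-[4-(benzyloxy)-3-methoxyphenyl]propan-1-ol, via B-alkyl borabicyclononane 3 (not isolated)
Conditions: 9-borabicyclo[3.3.1]nonane (9-BBN), THF, 0 °C to rt; then NaOH, H2O2, 0 °C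
Reagents that add atoms: hydrogen peroxide, OO; 9-borabicyclo[3.3.1]nonane, B1C2CCCC1CCC2 (its boron cage stays only in 3)
Why: Hydroboration–oxidation: the bulky dialkylborane places boron on the terminal carbon of the allyl group (anti-Markovnikov), and alkaline peroxide replaces boron by hydroxyl; the benzyl ether is inert.

Step 3
Reactants: 4 3-[4-(benzyloxy)-3-methoxyphenyl]propan-1-ol
Product: 5 3-[4-(benzyloxy)-3-methoxyphenyl]propanal
Conditions: 2,2,6,6-tetramethylpiperidin-1-oxyl (10 mol %), PhI(OAc)2, CH2Cl2, rt
Reagents that add atoms: none
Why: Oxoammonium-mediated alcohol oxidation stops at the aldehyde in a non-aqueous medium and leaves the electron-rich arene and the benzyl ether alone; 5 is used fresh.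

Step 4
Reactants: 5 3-[4-(benzyloxy)-3-methoxyphenyl]propanal; 6 allenylboronic acid pinacol ester
Product: 8 (3S)-1-[4-(benzyloxy)-3-methoxyphenyl]hex-5-yn-3-ol, via pinacol borate ester 7 (not isolated)
Conditions: (R)-3,3'-bis(2,4,6-triisopropylphenyl)-1,1'-binaphthyl-2,2'-diyl hydrogen phosphate (10 mol %), 4 Å MS, toluene, −30 °C; then aq. NaHCO3
Reagents that add atoms: none
Why: Chiral Brønsted acid-catalysed propargylboration: the allenylboronate adds through a closed six-membered transition state with allenyl-to-propargyl transposition, and the phosphoric acid, hydrogen-bonded to a boronate oxygen and to the formyl hydrogen, should shield the Si face so that the propargyl group reaches the Re face and sets C2 as (S). Aqueous work-up cleaves the O–B bond of 7.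

Step 5
Reactants: 9 syringaldehyde (4-hydroxy-3,5-dimethoxybenzaldehyde)
Product: 10 3,5-dimethoxy-4-[(triisopropylsilyl)oxy]benzaldehyde
Conditions: iPr3SiCl, imidazole, 4-(dimethylamino)pyridine (cat.), DMF, 40 °C
Reagents that add atoms: chlorotri(propan-2-yl)silane, CC(C)[Si](Cl)(C(C)C)C(C)C
Why: Silylation of a phenol; the bulky silyl group, flanked by two methoxy groups, should withstand the alkoxide of step 8 and the acetic acid of step 9, which a smaller silyl group on a phenol might not.

Step 6
Reactants: 10 3,5-dimethoxy-4-[(triisopropylsilyl)oxy]benzaldehyde
Product: 11 {3,5-dimethoxy-4-[(triisopropylsilyl)oxy]phenyl}methanol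
Conditions: NaBH4, MeOH, 0 °C
Reagents that add atoms: none
Why: Borohydride reduction of an aromatic aldehyde; the hindered aryl silyl ether tolerates cold methanolic borohydride.

Step 7
Reactants: 11 {3,5-dimethoxy-4-[(triisopropylsilyl)oxy]phenyl}methanol
Product: 12 [4-(bromomethyl)-2,6-dimethoxyphenoxy]tri(propan-2-yl)silane
Conditions: CBr4, PPh3, CH2Cl2, 0 °C; used at once
Reagents that add atoms: carbon tetrabromide, BrC(Br)(Br)Br
Why: Appel bromination under neutral conditions converts the electron-rich benzylic alcohol into the bromide without acid that could ionise it; the bromide is not stored or chromatographed.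

Step 8
Reactants: 8 (3S)-1-[4-(benzyloxy)-3-methoxyphenyl]hex-5-yn-3-ol; 12 [4-(bromomethyl)-2,6-dimethoxyphenoxy]tri(propan-2-yl)silane
Product: 13 {4-[({(3S)-1-[4-(benzyloxy)-3-methoxyphenyl]hex-5-yn-3-yl}oxy)methyl]-2,6-dimethoxyphenoxy}tri(propan-2-yl)silane
Conditions: NaH, Bu4NI (10 mol %), THF/DMF 4:1, 0 °C to rt
Reagents that add atoms: none
Why: Williamson etherification: after deprotonation of the hydroxyl group the oxygen of 8 displaces bromide (iodide catalysis) from the benzylic carbon, which forms the O1–C6 bond. Only the O–H bond of the stereocentre is touched, and one equivalent of hydride leaves the terminal alkyne C–H alone.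

Step 9
Reactants: 13 {4-[({(3S)-1-[4-(benzyloxy)-3-methoxyphenyl]hex-5-yn-3-yl}oxy)methyl]-2,6-dimethoxyphenoxy}tri(propan-2-yl)silane
Product: 14 (4S)-6-[4-(benzyloxy)-3-methoxyphenyl]-4-({3,5-dimethoxy-4-[(triisopropylsilyl)oxy]benzyl}oxy)hex-1-en-2-yl acetate
Conditions: [RuCl2(p-cymene)]2 (2 mol %), tri(2-furyl)phosphine (8 mol %), Na2CO3 (15 mol %), AcOH (3 equiv), toluene, 80 °C
Reagents that add atoms: acetic acid, CC(=O)O
Why: Ruthenium-catalysed Markovnikov hydro-acyloxylation of a terminal alkyne: acetate adds to the internal carbon of the metal-bound alkyne to give the 2-acetoxy-1-alkene. With the phenol still silylated, the benzylic ether behaves as a para-alkoxybenzyl ether, a class that tolerates these conditions.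

Step 10
Reactants: 14 (4S)-6-[4-(benzyloxy)-3-methoxyphenyl]-4-({3,5-dimethoxy-4-[(triisopropylsilyl)oxy]benzyl}oxy)hex-1-en-2-yl acetate
Product: 15 (4S)-6-[4-(benzyloxy)-3-methoxyphenyl]-4-[(4-hydroxy-3,5-dimethoxybenzyl)oxy]hex-1-en-2-yl acetate
Conditions: Bu4NF (1.1 equiv), AcOH (1.3 equiv), THF, 0 °C; taken on without storage
Reagents that add atoms: none
Why: Fluoride cleavage of an aryl silyl ether, which is far faster than attack of fluoride on an ester. The acetic acid buffer protonates the phenoxide as it forms, so it can neither take the acetyl group from the enol acetate nor start 1,6-elimination of the benzylic ether.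

Step 11
Reactants: 15 (4S)-6-[4-(benzyloxy)-3-methoxyphenyl]-4-[(4-hydroxy-3,5-dimethoxybenzyl)oxy]hex-1-en-2-yl acetate
Product: 18 (2S,6S)-6-{2-[4-(benzyloxy)-3-methoxyphenyl]ethyl}-2-(4-hydroxy-3,5-dimethoxyphenyl)oxan-4-one, via alkoxy quinone methide 16 (not isolated), via (E)-oxocarbenium ion 17 (not isolated)
Conditions: undivided cell, graphite anode, Pt cathode, Bu4NPF6 (0.1 M), dry CH2Cl2/(CF3)2CHOH 4:1, 5 mM, 0 °C, Ar, controlled potential at the first anodic wave of 15 (located by cyclic voltammetry), stopped at 2.0–2.2 F/mol
Reagents that add atoms: none
Why: Proposed new method: at the carbon anode the free syringyl phenol of 15, expected to oxidise well below the benzylated guaiacyl ring and the enol acetate, should lose two electrons and two protons (the second from the benzylic CH2) to give the alkoxy para-quinone methide 16, which the fluorinated alcohol and the acid released at the anode protonate on the carbonyl oxygen to the (E)-oxocarbenium ion 17. The terminal enol carbon then attacks C6 of 17 to form C5–C6, the O-acetyl oxocarbenium ion that results passes its acetyl group to the fluorinated alcohol to leave ketone 18, and the protons are reduced to dihydrogen at the platinum cathode, whose low overpotential keeps it from reducing 16 or 18. The closest known reaction types are the quinone (DDQ)-mediated oxidative C–H cyclisation of para-methoxybenzyl ethers onto enol acetates and the anodic conversion of 4-alkyl-2,6-dimethoxyphenols into quinone methides; the new element is their union, with an electrode in place of the quinone and a free phenol as the trigger. The oxane ring closes in a 6-endo-trig mode, a Prins-type closure in which both atoms of the C6=O1 bond and both carbons of the enol double bond end up inside the ring. The new stereocentre C6 is controlled by C2 through a chair transition state with the C2 chain and the aryl group of the (E)-oxocarbenium ion both equatorial, hence 2,6-cis and (6S) from (2S). The step needs chemoselective oxidation, secured by holding the potential at the phenol wave and limiting the charge. It also needs ring closure faster than seven-membered Friedel–Crafts attack by the guaiacyl ring or capture by outside nucleophiles, secured by the six-membered chair, the dry and weakly nucleophilic medium and high dilution. Survival of the product phenol should be helped because the C6–H of 18 is tertiary and ring-bound, so quinone-methide formation from 18 should be slower than from 15.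

Step 12
Reactants: 18 (2S,6S)-6-{2-[4-(benzyloxy)-3-methoxyphenyl]ethyl}-2-(4-hydroxy-3,5-dimethoxyphenyl)oxan-4-one
Product: 19 (2S,4R,6S)-2-{2-[4-(benzyloxy)-3-methoxyphenyl]ethyl}-6-(4-hydroxy-3,5-dimethoxyphenyl)oxan-4-ol
Conditions: NaBH4, MeOH, −40 °C to −20 °C
Reagents that add atoms: none
Why: Borohydride reduction of a 2,6-cis-disubstituted oxan-4-one: the small hydride attacks axially on the chair with both substituents equatorial, which should give the equatorial (4R) alcohol, cis to both substituents.

Step 13
Reactants: 19 (2S,4R,6S)-2-{2-[4-(benzyloxy)-3-methoxyphenyl]ethyl}-6-(4-hydroxy-3,5-dimethoxyphenyl)oxan-4-ol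
Product: 20 (2S,4R,6S)-2-(4-hydroxy-3,5-dimethoxyphenyl)-6-[2-(4-hydroxy-3-methoxyphenyl)ethyl]oxan-4-ol (CNP0302691.1)
Conditions: H2 (1 atm), 10% Pd/C, EtOAc, rt
Reagents that add atoms: none
Why: Catalytic hydrogenolysis of an aryl benzyl ether, the fastest-cleaving class of benzyl ether; in a neutral aprotic solvent at atmospheric pressure the cyclic benzylic C6–O1 bond should survive, and no stereocentre is touched.

## Compound list

1 | eugenol (4-allyl-2-methoxyphenol) | COc1cc(CC=C)ccc1O | starting material
2 | 1-(benzyloxy)-2-methoxy-4-(prop-2-en-1-yl)benzene | COc1cc(CC=C)ccc1OCc1ccccc1 | intermediate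
3 | 9-{3-[4-(benzyloxy)-3-methoxyphenyl]propyl}-9-borabicyclo[3.3.1]nonane | COc1cc(CCCB2C3CCCC2CCC3)ccc1OCc1ccccc1 | intermediate (not isolated)
4 | 3-[4-(benzyloxy)-3-methoxyphenyl]propan-1-ol | COc1cc(CCCO)ccc1OCc1ccccc1 | intermediate
5 | 3-[4-(benzyloxy)-3-methoxyphenyl]propanal | COc1cc(CCC=O)ccc1OCc1ccccc1 | intermediate
6 | allenylboronic acid pinacol ester (4,4,5,5-tetramethyl-2-(propa-1,2-dien-1-yl)-1,3,2-dioxaborolane) | C=C=CB1OC(C)(C)C(C)(C)O1 | starting material
7 | 2-({(3S)-1-[4-(benzyloxy)-3-methoxyphenyl]hex-5-yn-3-yl}oxy)-4,4,5,5-tetramethyl-1,3,2-dioxaborolane | COc1cc(CC[C@H](OB2OC(C)(C)C(C)(C)O2)CC#C)ccc1OCc1ccccc1 | intermediate (not isolated)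
8 | (3S)-1-[4-(benzyloxy)-3-methoxyphenyl]hex-5-yn-3-ol | COc1cc(CC[C@H](O)CC#C)ccc1OCc1ccccc1 | intermediate
9 | syringaldehyde (4-hydroxy-3,5-dimethoxybenzaldehyde) | COc1cc(C=O)cc(OC)c1O | starting material
10 | 3,5-dimethoxy-4-[(triisopropylsilyl)oxy]benzaldehyde | COc1cc(C=O)cc(OC)c1O[Si](C(C)C)(C(C)C)C(C)C | intermediate
11 | {3,5-dimethoxy-4-[(triisopropylsilyl)oxy]phenyl}methanol | COc1cc(CO)cc(OC)c1O[Si](C(C)C)(C(C)C)C(C)C | intermediate
12 | [4-(bromomethyl)-2,6-dimethoxyphenoxy]tri(propan-2-yl)silane | COc1cc(CBr)cc(OC)c1O[Si](C(C)C)(C(C)C)C(C)C | intermediate
13 | {4-[({(3S)-1-[4-(benzyloxy)-3-methoxyphenyl]hex-5-yn-3-yl}oxy)methyl]-2,6-dimethoxyphenoxy}tri(propan-2-yl)silane | COc1cc(CC[C@H](OCc2cc(OC)c(O[Si](C(C)C)(C(C)C)C(C)C)c(OC)c2)CC#C)ccc1OCc1ccccc1 | intermediate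
14 | (4S)-6-[4-(benzyloxy)-3-methoxyphenyl]-4-({3,5-dimethoxy-4-[(triisopropylsilyl)oxy]benzyl}oxy)hex-1-en-2-yl acetate | COc1cc(CC[C@H](OCc2cc(OC)c(O[Si](C(C)C)(C(C)C)C(C)C)c(OC)c2)CC(OC(C)=O)=C)ccc1OCc1ccccc1 | intermediate
15 | (4S)-6-[4-(benzyloxy)-3-methoxyphenyl]-4-[(4-hydroxy-3,5-dimethoxybenzyl)oxy]hex-1-en-2-yl acetate | COc1cc(CC[C@H](OCc2cc(OC)c(O)c(OC)c2)CC(OC(C)=O)=C)ccc1OCc1ccccc1 | intermediate
16 | (4S)-6-[4-(benzyloxy)-3-methoxyphenyl]-4-[(3,5-dimethoxy-4-oxocyclohexa-2,5-dien-1-ylidene)methoxy]hex-1-en-2-yl acetate | COC1=CC(=CO[C@@H](CCc2ccc(OCc3ccccc3)c(OC)c2)CC(OC(C)=O)=C)C=C(OC)C1=O | intermediate (not isolated)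
17 | (E)-{(4S)-2-acetoxy-6-[4-(benzyloxy)-3-methoxyphenyl]hex-1-en-4-yl}(4-hydroxy-3,5-dimethoxybenzylidene)oxonium | COc1cc(/C=[O+]/[C@@H](CCc2ccc(OCc3ccccc3)c(OC)c2)CC(OC(C)=O)=C)cc(OC)c1O | intermediate (not isolated)
18 | (2S,6S)-6-{2-[4-(benzyloxy)-3-methoxyphenyl]ethyl}-2-(4-hydroxy-3,5-dimethoxyphenyl)oxan-4-one | COc1cc(CC[C@H]2CC(=O)C[C@@H](c3cc(OC)c(O)c(OC)c3)O2)ccc1OCc1ccccc1 | intermediate
19 | (2S,4R,6S)-2-{2-[4-(benzyloxy)-3-methoxyphenyl]ethyl}-6-(4-hydroxy-3,5-dimethoxyphenyl)oxan-4-ol | COc1cc(CC[C@H]2C[C@@H](O)C[C@@H](c3cc(OC)c(O)c(OC)c3)O2)ccc1OCc1ccccc1 | intermediate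
20 | (2S,4R,6S)-2-(4-hydroxy-3,5-dimethoxyphenyl)-6-[2-(4-hydroxy-3-methoxyphenyl)ethyl]oxan-4-ol | COc1cc(CC[C@H]2C[C@@H](O)C[C@@H](c3cc(OC)c(O)c(OC)c3)O2)ccc1O | target

## Step count and least certain steps

Total step count: 13. Longest linear sequence: 10 steps (1, 2, 3, 4, 8, 9, 10, 11, 12, 13) from 1 to 20; steps 5 to 7 form the three-step side branch from 9 to 12.

**Step 11 (key step, new method).**
- Most likely failure: over-oxidation, because the phenol of 18 oxidises at the same potential as that of 15, and charge passed beyond two faradays per mole would start quinone-methide chemistry at C6 of the product, with ring opening or loss of configuration.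
- Second failure: hydrolytic cleavage of the oxocarbenium ion by adventitious water (oxidative debenzylation in place of cyclisation).
- Third failure: intermolecular capture of the quinone methide by a second phenol or arene if the ring closure is slow.
- Fallback, of known type, sets out from 14 and returns at 18. Compound 14, whose silylated benzylic ether is an electron-rich para-alkoxybenzyl-type ether, is treated with 2,3-dichloro-5,6-dicyano-1,4-benzoquinone, 2,6-dichloropyridine, LiClO4 and 4 Å molecular sieves in 1,2-dichloroethane. Hydride abstraction from the benzylic CH2 and 6-endo attack of the enol acetate, the established quinone-mediated oxidative C–H cyclisation, should give (2S,6S)-6-{2-[4-(benzyloxy)-3-methoxyphenyl]ethyl}-2-{3,5-dimethoxy-4-[(triisopropylsilyl)oxy]phenyl}oxan-4-one F1. Bu4NF buffered with acetic acid in THF at 0 °C then frees the phenol to give 18; at that stage no enol acetate is left to interfere.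

**Step 4.**
- Most likely failure: insufficient facial selectivity, since unbranched aliphatic aldehydes are the less selective substrate class for acid-catalysed propargylboration, and the sense of induction rests on a model.
- Fallback sets out from 5 and returns at 8. Corey–Chaykovsky methylenation of 5 (trimethylsulfonium iodide, KOtBu, DMSO/THF) gives racemic 2-{2-[4-(benzyloxy)-3-methoxyphenyl]ethyl}oxirane F2. Hydrolytic kinetic resolution with (S,S)-N,N'-bis(3,5-di-tert-butylsalicylidene)cyclohexane-1,2-diaminocobalt acetate (trivalent cobalt) and 0.55 equivalents of water, using the antipode of the catalyst expected to leave the (S)-epoxide unreacted, gives (2S)-2-{2-[4-(benzyloxy)-3-methoxyphenyl]ethyl}oxirane F3. Opening of F3 at its CH2 terminus with lithium acetylide–ethylenediamine complex in DMSO gives 8 with the stereocentre untouched.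

**Step 8.**
- Most likely failure: ionisation and self-condensation of the very electron-rich bromide 12 before it is alkylated, or transfer of the silyl group from the aryl oxygen to the alkoxide.
- Fallback sets out from 11 (with 8) and returns at 13. Alcohol 11 is converted with Cl3CCN and catalytic 1,8-diazabicyclo[5.4.0]undec-7-ene into {3,5-dimethoxy-4-[(triisopropylsilyl)oxy]phenyl}methyl 2,2,2-trichloroethanimidate F4. F4 alkylates 8 under catalysis by camphorsulfonic acid in CH2Cl2 at 0 °C, an acid-promoted benzylation that needs no alkoxide and no benzylic halide.

**Step 10.**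
- Most likely failure: acetyl transfer from the enol acetate to the phenoxide, or cleavage of the enol acetate by fluoride, before the buffer intervenes.
- Fallback sets out from 13 and returns at 15, reversing the order of the two operations. Desilylation of 13 with Bu4NF in THF at 0 °C, where no acyl group is present, gives 4-[({(3S)-1-[4-(benzyloxy)-3-methoxyphenyl]hex-5-yn-3-yl}oxy)methyl]-2,6-dimethoxyphenol F5. The ruthenium-catalysed addition of acetic acid is then run on F5 at the lowest workable temperature (about 50 to 60 °C, longer time) to give 15.

**Step 13.**
- Most likely failure: competing hydrogenolysis of the benzylic C6–O1 bond, which would open the ring, because that bond is activated by the para-hydroxyl group.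
- Fallback sets out from 19 and returns at 20 without a new isolated compound (F0). The aryl benzyl ether is cleaved with BCl3 and pentamethylbenzene as a non-basic cation scavenger in CH2Cl2 at −78 °C, followed by methanol quench; this is a Lewis-acid dealkylation in place of a reduction.

## Further compounds

F1 | step 11 | (2S,6S)-6-{2-[4-(benzyloxy)-3-methoxyphenyl]ethyl}-2-{3,5-dimethoxy-4-[(triisopropylsilyl)oxy]phenyl}oxan-4-one | COc1cc(CC[C@H]2CC(=O)C[C@@H](c3cc(OC)c(O[Si](C(C)C)(C(C)C)C(C)C)c(OC)c3)O2)ccc1OCc1ccccc1
F2 | step 4 | rac-2-{2-[4-(benzyloxy)-3-methoxyphenyl]ethyl}oxirane | COc1cc(CCC2CO2)ccc1OCc1ccccc1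
F3 | step 4 | (2S)-2-{2-[4-(benzyloxy)-3-methoxyphenyl]ethyl}oxirane | COc1cc(CC[C@H]2CO2)ccc1OCc1ccccc1
F4 | step 8 | {3,5-dimethoxy-4-[(triisopropylsilyl)oxy]phenyl}methyl 2,2,2-trichloroethanimidate | COc1cc(COC(=N)C(Cl)(Cl)Cl)cc(OC)c1O[Si](C(C)C)(C(C)C)C(C)C
F5 | step 10 | 4-[({(3S)-1-[4-(benzyloxy)-3-methoxyphenyl]hex-5-yn-3-yl}oxy)methyl]-2,6-dimethoxyphenol | COc1cc(CC[C@H](OCc2cc(OC)c(O)c(OC)c2)CC#C)ccc1OCc1ccccc1
F0 | step 13 | none | none
A1 | alternative 1 | 2-(tert-butyldimethylsilyl)-1,3-dithiane | CC(C)(C)[Si](C)(C)C1SCCCS1
A2 | alternative 1 | (2S)-2-{2-[4-(benzyloxy)-3-methoxyphenyl]ethyl}oxirane | COc1cc(CC[C@H]2CO2)ccc1OCc1ccccc1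
A3 | alternative 1 | (2R)-2-[4-(benzyloxy)-3,5-dimethoxyphenyl]oxirane | C1[C@H](O1)c2cc(OC)c(OCc3ccccc3)c(OC)c2
A4 | alternative 1 | (1S)-1-[4-(benzyloxy)-3,5-dimethoxyphenyl]-2-{2-[(2S)-4-[4-(benzyloxy)-3-methoxyphenyl]-2-[(tert-butyldimethylsilyl)oxy]butyl]-1,3-dithian-2-yl}ethan-1-ol | COc1cc(CC[C@H](O[Si](C)(C)C(C)(C)C)CC2(C[C@H](O)c3cc(OC)c(OCc4ccccc4)c(OC)c3)SCCCS2)ccc1OCc1ccccc1
A5 | alternative 2 | (3S)-3-[4-(benzyloxy)-3,5-dimethoxyphenyl]-3-hydroxypropanoic acid | OC(=O)C[C@H](O)c1cc(OC)c(OCc2ccccc2)c(OC)c1
A6 | alternative 2 | (2R,4S)-4-[4-(benzyloxy)-3,5-dimethoxyphenyl]-2-{2-[4-(benzyloxy)-3-methoxyphenyl]ethyl}-6-methylidene-1,3-dioxane | C=C1C[C@@H](c2cc(OC)c(OCc3ccccc3)c(OC)c2)O[C@@H](CCc2ccc(OCc3ccccc3)c(OC)c2)O1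
A7 | alternative 2 | (2S,6S)-2-[4-(benzyloxy)-3,5-dimethoxyphenyl]-6-{2-[4-(benzyloxy)-3-methoxyphenyl]ethyl}oxan-4-one | COc1cc(CC[C@H]2CC(=O)C[C@@H](c3cc(OC)c(OCc4ccccc4)c(OC)c3)O2)ccc1OCc1ccccc1
A8 | alternative 3 | 1,3-dimethoxypropan-2-one | COCC(=O)COC
A9 | alternative 3 | 2-[(2S,4R,6S)-6-{2-[4-(benzyloxy)-3-methoxyphenyl]ethyl}-4-[(tert-butyldimethylsilyl)oxy]oxan-2-yl]-3-(dimethylamino)prop-2-enal (alkene geometry not fixed) | COc1cc(CC[C@H]2C[C@@H](O[Si](C)(C)C(C)(C)C)C[C@@H](C(C=O)=CN(C)C)O2)ccc1OCc1ccccc1
A10 | alternative 3 | 4-[(2S,4R,6S)-6-{2-[4-(benzyloxy)-3-methoxyphenyl]ethyl}-4-[(tert-butyldimethylsilyl)oxy]oxan-2-yl]-2,6-dimethoxyphenol | COc1cc(CC[C@H]2C[C@@H](O[Si](C)(C)C(C)(C)C)C[C@@H](c3cc(OC)c(O)c(OC)c3)O2)ccc1OCc1ccccc1
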